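The readings are calculated with made-up constants; the scatter is artificial.

Two questions stand on this flask, and both ask how the rate of making target, at the mark of 5.0 % conversion, answers to more free catalyst.

* factor on the rate of making target when 5.0 % of the starting material are converted if free catalyst is charged twice over
* factor on the rate when 5.0 % of the starting material are converted if free catalyst is charged at 10 mol% instead

| setting | amber | violet | red | flask |
|---|---|---|---|---|
| starting material | 5.0 × 10⁻⁴ M | 5.0 × 10⁻⁴ M | 5.0 × 10⁻⁴ M | 5.0 × 10⁻⁴ M |
| protic impurity | 0.25 mM | 0.25 mM | 0.38 mM | 0.250 mM |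
| free catalyst | 0.95 mol% | 1.4 mol% | 1.9 mol% | 1.9 mol% |
| remark | run made earlier | run made earlier | run made earlier |  |

| run | time / min | target / % | starting material / % |
|---|---|---|---|
| amber | 0.667 | 24.3 | 24.0 |
| amber | 1.33 | 42.4 | 8.4 |
| amber | 2.00 | 46.0 | 2.9 |
| amber | 3.00 | 51.1 | 0.5 |
| amber | 4.00 | 50.4 | 0 |
| amber | 5.00 | 50.2 | 0.8 |
| violet | 0.250 | 14.8 | 36.9 |
| violet | 0.667 | 33.5 | 15.1 |
| violet | 1.33 | 48.3 | 2.6 |
| violet | 2.00 | 50.1 | 0.9 |
| violet | 3.00 | 49.6 | 0 |
| violet | 4.00 | 49.6 | 0 |
| violet | 5.00 | 50.1 | 1.5 |
| red | 1.00 | 25.7 | 0 |
| red | 2.00 | 24.7 | 0 |
| red | 3.00 | 24.8 | 0.2 |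
| red | 4.00 | 25.2 | 0 |
| red | 5.00 | 25.1 | 0 |

(scatter of a reading: 1 percentage point)

- what was read earlier has a scatter of 1 percentage point, one standard deviation
- what is bound to the catalyst counts as converted

The runs show target levelling off near the part of the starting material that the protic impurity leaves, 50.2 % in the amber run and 25.1 % in the red run with its larger impurity charge. In the violet run, target plus starting material already stands at 51.7 % after 0.250 min, so the impurity works early and competes for the same conversion as the catalyst.

What is bound to the catalyst counts as converted, so write the balance of the catalyst: free plus bound equals the charge, and bound cannot pass the conversion at the mark. This gives the free floor, one minus the mark conversion over the catalyst charge, the smallest share of the catalyst that stays free there. At 10 mol% you get 50.0 %, while a doubled charge of 0.0380 lies below the mark and has no floor.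

Now take two extreme versions of this flask. If the rate follows the charge, you get factors of 2 and 5.26. If instead the rate follows the bound catalyst and binding goes as far as it can, bound is the charge up to the 5.0 % of the mark, and you get 2 and 2.63. My own reckoning takes these two versions as its bracket: about 2 for doubling, and between 2.63 and 5.26 at 10 mol%.

The forecast says 2 and 3.4, the second above the lower end of my bracket and below its upper end, on the grounds that “Complex is capped at 5 or less, some conversion being by-product”.

The simulation gives 1.52 and 1.88, each lower than the lower end of my bracket, from these steps:

    starting material + free catalyst ⇌ catalyst intermediate A (K = 91000 /M, k = 9600 /M/s)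
    catalyst intermediate A ⇌ catalyst intermediate B (K = 30.0, k = 2.00 /s)
    catalyst intermediate B → free catalyst + target (k = 2.30 /s)
    starting material + protic impurity → quenched substrate (k = 1500 /M/s)

At the mark with 10 mol%, 73.6 % of the catalyst is free, above the free floor of 50.0 %, so the bound forms hold 2.6 mol% of the 5.0 % converted.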